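From 4.00 h on, the electrophile in the theta and gamma flasks stood about level, given the scatter of 2 percentage points, with 65% of it still present in theta at 8.00 h, so the coupling had stalled with electrophile still in the flask.

| flask | electrophile | nucleophile | remark | time |
|---|---|---|---|---|
| theta | 15 mM | 10.5 mM | run made earlier |  |
| gamma | 20 mM | 10.5 mM | run made earlier |  |
| noon | 10 mM | 10.0 mM |  | 25 h |
| autumn | 10 mM | 16.0 mM |  | 25 h |

| run | time / h | electrophile / % | target / % |
|---|---|---|---|
| theta | 2.00 | 72 | 31 |
| theta | 4.00 | 63 | 34 |
| theta | 5.00 | 68 | 32 |
| theta | 8.00 | 65 | 33 |
| gamma | 0.833 | 81 | 18 |
| gamma | 2.00 | 76 | 22 |
| gamma | 4.00 | 73 | 22 |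
| gamma | 6.00 | 74 | 26 |
| gamma | 8.00 | 72 | 24 |

(each reading ± 2 percentage points)

- part of the electrophile that has reacted at the end, noon
- part of the electrophile that has reacted at the end, autumn
- what raising the concentration of nucleophile from its lowest to its highest value here does to the part of the electrophile that has reacted (changes below 5 percentage points count as none) (no change / it falls / it rises)

I reckoned the amount reacted in two ways, averaging the readings from 4.00 h on. By electrophile lost, theta gave 5.20 mM and gamma 5.40 mM. By target made, theta gave 4.95 mM and gamma 4.80 mM.

The first way came to about half of the charged nucleophile, although gamma held more electrophile. I read this as a toll: one nucleophile couples, and the acid set free takes a second as protonated nucleophile, which makes the nucleophile the limiting reagent. On that first round, noon reaches 50.0% and autumn 80.0%.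

The two ways parted by 0.250 mM in theta and 0.600 mM in gamma, weak readings at this scatter. I took the target way as the one that cheats, since the proposed step of acid set free with target removes target, while the electrophile way still counts that material as reacted. That step also spares a nucleophile for each side product formed, so I went round again: setting aside free nucleophile, dormant form and free acid set free, reacted electrophile is about the charged [nucleophile] plus [side product], divided by two.

Taking the mean gap as grown steadily up to 8.00 h, I got 1.33 mM of side product by 25 h, and I call this the refund. Assuming both flasks level off within 25 h, noon comes to 56.6% and autumn to 86.6%.

The forecast gave 49% for noon and 78% for autumn, and it rises for the trend, reasoning that “each coupling releasing acid that ties up a second nucleophile”, and its figures stood below mine.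

The noon flask reacted 54.9% of its electrophile and the autumn flask 82.0%, and the answer on the trend was that it rises, by 27 points.

    electrophile + nucleophile → acid set free + target (k = 61.0 /M/h)
    nucleophile + acid set free ⇌ protonated nucleophile, settled at all times (K = 1.80 × 10⁵ /M)
    nucleophile ⇌ dormant form (K = 0.810, k = 0.780 /h)
    acid set free + target → side product (k = 55.0 /M/h)

At 25.0 h the noon flask held 9.38% of its electrophile as side product, which is 0.938 mM, less than the refund. For a neighbour flask, like noon but charged with 25 mM of electrophile, my rule with the same refund gives 22.7%, and that flask reacted 25.5%.

The numbers in the tables come from a simulation for substances that don't exist; noise was put on by code.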